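## Retrosynthetic overview

1. Ring B (the ten-membered carbocycle) is closed last, by ring-closing metathesis across C1=C2 of an acyclic triene diol; the ring enforces the Z olefin.
2. Ring A (the cis-fused methylidene lactone) is closed before it: C6–C7 by syn-selective allylboration of a (Z)-enal (C1–C6, C15) with a 2-(methoxycarbonyl)allylboronate (C7–C14), then C6–O by lactonisation.
3. Key step: the C8–O bond, the C8 stereocentre and the tiglate are installed together by an enantioselective palladium-catalysed 1,4-acyloxychlorination of a 2-(methoxycarbonyl)-1,3-diene with tiglic acid; the allylic chloride it leaves is borylated.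
4. The diene comes from (R)-linalool (C10 from the chiral pool) by ozonolysis, Morita–Baylis–Hillman reaction and dehydration.
5. The enal comes from acrolein and methyl propiolate by asymmetric alkynylation (C3), syn-carbocupration (Z-C4=C5), reduction and oxidation.

Assumptions: germacrane numbering is used for the target carbons (C3 secondary carbinol, C6 lactone O–CH, C7 ring-fusion CH, C8 tigloyloxy carbon, C10 tertiary carbinol, C11–C13 methylidene lactone carbons). The target SMILES is read as the cis-fused lactone with 3R,6S,7R,8R,10R and Z olefins at C1=C2 and C4=C5. Where the hand of a chiral catalyst or reagent is named, the antipode that gives the stated configuration is meant if the sense of induction turns out opposite.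

## Route

Step 1
Reactants: 1 (R)-(−)-linalool
Product: 2 (3R)-3,7-dimethyl-3-(triethylsilyloxy)octa-1,6-diene
Conditions: TESOTf, 2,6-lutidine, CH2Cl2, −78 → 0 °C
Reagents that add atoms: triethylsilyl trifluoromethanesulfonate, CC[Si](CC)(CC)OS(=O)(=O)C(F)(F)F
Why: Silyl ether formation on the tertiary allylic alcohol blocks lactol formation after step 2 and leaves the C10 stereocentre, taken from the chiral pool, untouched.

Step 2
Reactants: 2 (3R)-3,7-dimethyl-3-(triethylsilyloxy)octa-1,6-diene
Product: 4 (4R)-4-methyl-4-(triethylsilyloxy)hex-5-enal, via ozonide 3 (not isolated)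
Conditions: O3 (1.0 equiv), CH2Cl2, −78 °C; then PPh3, −78 → 23 °C
Reagents that add atoms: ozone, [O-][O+]=O
Why: Chemoselective ozonolysis with reductive work-up, because ozone cleaves the electron-rich trisubstituted olefin much faster than the hindered vinyl group on the quaternary silyloxy carbon.

Step 3
Reactants: 4 (4R)-4-methyl-4-(triethylsilyloxy)hex-5-enal; 5 methyl acrylate
Product: 6 methyl (6R)-3-hydroxy-6-methyl-2-methylidene-6-(triethylsilyloxy)oct-7-enoate
Conditions: DABCO (1 equiv), methyl acrylate (3 equiv), MeOH, 23 °C, 3 d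
Reagents that add atoms: none
Why: The Morita–Baylis–Hillman reaction joins the acrylate α-carbon (C11) to C7; the new carbinol centre forms as a mixture and is erased in step 4.

Step 4
Reactants: 6 methyl (6R)-3-hydroxy-6-methyl-2-methylidene-6-(triethylsilyloxy)oct-7-enoate
Product: 8 methyl (3E,6R)-6-methyl-2-methylidene-6-(triethylsilyloxy)octa-3,7-dienoate, via mesylate 7 (not isolated)
Conditions: MsCl, Et3N, CH2Cl2, 0 °C; then DBU, 0 → 23 °C
Reagents that add atoms: none
Why: Mesylation and base-induced elimination give the conjugated diene, E at C7=C8 for steric reasons; it is used at once because 2-alkoxycarbonyl dienes slowly dimerise by Diels–Alder reaction.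

Step 5
Reactants: 8 methyl (3E,6R)-6-methyl-2-methylidene-6-(triethylsilyloxy)octa-3,7-dienoate; 9 tiglic acid [(2E)-2-methylbut-2-enoic acid]
Product: 10 methyl (2Z,4R,6R)-2-(chloromethyl)-6-methyl-4-{[(2E)-2-methylbut-2-enoyl]oxy}-6-(triethylsilyloxy)octa-2,7-dienoate
Conditions: PdCl2(MeCN)2 (5 mol%), t-BuPyOx (6 mol%, the antipode that sets C8 as R), p-benzoquinone (1.5 equiv), LiCl (2 equiv), tiglic acid (4 equiv), acetone, 23 °C
Reagents that add atoms: lithium chloride, [Li+].[Cl-]
Why: Proposed new method: a chiral pyridine–oxazoline complex of divalent palladium binds the more electron-rich C7=C8 olefin of the cross-conjugated diene, tiglate attacks the diene terminus C8 anti to the metal (acyloxypalladation, which sets C8 as R under ligand control), and benzoquinone-assisted chloride attack on the resulting 2-(methoxycarbonyl)allyl palladium fragment at its unhindered CH2 end (C13) gives the conjugated (Z)-allylic chloride while benzoquinone reoxidises the zerovalent palladium released; the closest known reactions are Bäckvall's racemic palladium-catalysed 1,4-acetoxychlorination and 1,4-diacyloxylation of simple 1,3-dienes (isoprene takes the carboxylate at the terminus of its more electron-rich olefin and chloride at the other end) and ligand-controlled enantioselective oxypalladation of olefins, neither shown on a 2-alkoxycarbonyl diene, with an unsaturated acid, or with enantiocontrol.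

Step 6
Reactants: 10 methyl (2Z,4R,6R)-2-(chloromethyl)-6-methyl-4-{[(2E)-2-methylbut-2-enoyl]oxy}-6-(triethylsilyloxy)octa-2,7-dienoate
Product: 11 methyl (2E,4R,6R)-6-methyl-4-{[(2E)-2-methylbut-2-enoyl]oxy}-2-[(4,4,5,5-tetramethyl-1,3,2-dioxaborolan-2-yl)methyl]-6-(triethylsilyloxy)octa-2,7-dienoate
Conditions: B2pin2 (1.1 equiv), Pd2(dba)3 (2.5 mol%), toluene, 40 °C
Reagents that add atoms: bis(pinacolato)diboron, CC1(C)OB(OC1(C)C)B1OC(C)(C)C(C)(C)O1
Why: Miyaura-type allylic borylation, in which zerovalent palladium ionises the primary allylic chloride much faster than the secondary allylic tiglate and boron goes to the unhindered CH2 terminus with the olefin geometry kept (C8 cis to CH2B); unlike an allylzinc or allylindium reagent, the boronate does not expel the neighbouring acyloxy group.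

Step 7
Reactants: 12 acrolein (prop-2-enal); 13 methyl propiolate (methyl prop-2-ynoate)
Product: 15 methyl (4R)-4-hydroxyhex-5-en-2-ynoate, via alkynylzinc 14 (not isolated)
Conditions: (S,S)-ProPhenol (10 mol%), Me2Zn (3 equiv), methyl propiolate (3 equiv), toluene, 0 °C; then acrolein (slow addition), 4 °C; aq. NH4Cl
Reagents that add atoms: none
Why: Trost's ProPhenol–dinuclear zinc asymmetric alkynylation of an α,β-unsaturated aldehyde, in which the chiral catalyst pocket fixes the aldehyde face and sets C3 as R.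

Step 8
Reactants: 15 methyl (4R)-4-hydroxyhex-5-en-2-ynoate
Product: 16 methyl (4R)-4-(triethylsilyloxy)hex-5-en-2-ynoate
Conditions: TESCl, imidazole, DMF, 0 °C
Reagents that add atoms: chlorotriethylsilane, CC[Si](CC)(CC)Cl
Why: Silylation of the secondary alcohol prevents butenolide formation in step 9 and lactol or furan formation at the aldehyde stage.

Step 9
Reactants: 16 methyl (4R)-4-(triethylsilyloxy)hex-5-en-2-ynoate
Product: 18 methyl (2Z,4R)-3-methyl-4-(triethylsilyloxy)hexa-2,5-dienoate, via alkenylcuprate 17 (not isolated)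
Conditions: Me2CuLi (1.2 equiv), THF, −78 °C; sat. aq. NH4Cl at −78 °C
Reagents that add atoms: lithium dimethylcuprate, [Li+].C[Cu-]C
Why: Syn-carbocupration of the ynoate and protonation with retention at −78 °C place the new methyl group (C15) cis to H5, so C3 and the ester carbon are cis, which is the Z-C4=C5 olefin.

Step 10
Reactants: 18 methyl (2Z,4R)-3-methyl-4-(triethylsilyloxy)hexa-2,5-dienoate
Product: 19 (2Z,4R)-3-methyl-4-(triethylsilyloxy)hexa-2,5-dien-1-ol
Conditions: i-Bu2AlH (2.2 equiv), CH2Cl2, −78 °C; aq. potassium sodium tartrate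
Reagents that add atoms: none
Why: 1,2-Reduction of the enoate to the allylic alcohol at low temperature leaves the Z olefin and the silyl ether intact.

Step 11
Reactants: 19 (2Z,4R)-3-methyl-4-(triethylsilyloxy)hexa-2,5-dien-1-ol
Product: 20 (2Z,4R)-3-methyl-4-(triethylsilyloxy)hexa-2,5-dienal
Conditions: Dess–Martin periodinane, NaHCO3, CH2Cl2, 0 °C
Reagents that add atoms: none
Why: Buffered Dess–Martin oxidation gives the Z-enal without isomerisation; it is used at once.

Step 12
Reactants: 11 the allylboronate from step 6; 20 (2Z,4R)-3-methyl-4-(triethylsilyloxy)hexa-2,5-dienal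
Product: 22 (1R,3R)-3-methyl-1-{(2S,3R)-4-methylidene-2-[(1Z,3R)-2-methyl-3-(triethylsilyloxy)penta-1,4-dien-1-yl]-5-oxooxolan-3-yl}-3-(triethylsilyloxy)pent-4-en-1-yl (2E)-2-methylbut-2-enoate, via hydroxy ester 21 (not isolated)
Conditions: Sc(OTf)3 (10 mol%), toluene, −78 → −40 °C; aq. NaHCO3; then PPTS (10 mol%), CH2Cl2, 23 °C
Reagents that add atoms: none
Why: Hall-type Lewis-acid-catalysed allylboration through a closed chair transition state, in which C8 (cis to CH2B) sits axial and so gives the 6,7-syn adduct (hence the cis lactone after acyl transfer with loss of methanol), while the aldehyde approaches the allyl face anti to the C9 branch with H8 eclipsing the CH2B group, which gives 7R and therefore 6S.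

Step 13
Reactants: 22 the bis(triethylsilyl) lactone from step 12
Product: 23 (1R,3R)-3-hydroxy-1-{(2S,3R)-2-[(1Z,3R)-3-hydroxy-2-methylpenta-1,4-dien-1-yl]-4-methylidene-5-oxooxolan-3-yl}-3-methylpent-4-en-1-yl (2E)-2-methylbut-2-enoate
Conditions: HF·pyridine, pyridine, THF, 0 → 23 °C
Reagents that add atoms: none
Why: Fluoride cleaves both triethylsilyl ethers under pyridine-buffered conditions that spare the tiglate, the methylidene lactone and the acid-sensitive bis-allylic carbinol.

Step 14
Reactants: 23 the triene diol from step 13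
Product: 24 (3aR,4R,6R,7Z,9R,10Z,11aS)-6,9-dihydroxy-6,10-dimethyl-3-methylidene-2-oxo-2,3,3a,4,5,6,9,11a-octahydrocyclodeca[b]furan-4-yl (2E)-2-methylbut-2-enoate
Conditions: RuCl2(PCy3)2(=CHPh) (first-generation Grubbs catalyst, 10 mol%), CH2Cl2 (0.5 mM), 40 °C
Reagents that add atoms: none
Why: Ring-closing olefin metathesis, in which both vinyl groups are activated by an allylic hydroxyl (as in the fast metathesis of linalool), the first-generation catalyst leaves the electron-poor methylidene lactone and tiglate alone, high dilution favours cyclisation, and the cis-fused lactone together with the Z-C4=C5 olefin makes the Z-C1=C2 cyclodecadiene the accessible isomer.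

## Compound list

1 | (R)-(−)-linalool, (3R)-3,7-dimethylocta-1,6-dien-3-ol | CC(C)=CCC[C@@](C)(O)C=C | starting material
2 | (3R)-3,7-dimethyl-3-(triethylsilyloxy)octa-1,6-diene | CC(C)=CCC[C@@](C)(O[Si](CC)(CC)CC)C=C | intermediate
3 | ozonide, 3,3-dimethyl-5-[(3R)-3-methyl-3-(triethylsilyloxy)pent-4-en-1-yl]-1,2,4-trioxolane | CC1(C)OOC(CC[C@@](C)(O[Si](CC)(CC)CC)C=C)O1 | intermediate
4 | (4R)-4-methyl-4-(triethylsilyloxy)hex-5-enal | O=CCC[C@@](C)(O[Si](CC)(CC)CC)C=C | intermediate
5 | methyl acrylate | C=CC(=O)OC | starting material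
6 | methyl (6R)-3-hydroxy-6-methyl-2-methylidene-6-(triethylsilyloxy)oct-7-enoate (both C3 epimers) | C=C(C(=O)OC)C(O)CC[C@@](C)(O[Si](CC)(CC)CC)C=C | intermediate
7 | mesylate, methyl (6R)-3-(methanesulfonyloxy)-6-methyl-2-methylidene-6-(triethylsilyloxy)oct-7-enoate | C=C(C(=O)OC)C(OS(C)(=O)=O)CC[C@@](C)(O[Si](CC)(CC)CC)C=C | intermediate
8 | methyl (3E,6R)-6-methyl-2-methylidene-6-(triethylsilyloxy)octa-3,7-dienoate | C=C(C(=O)OC)/C=C/C[C@@](C)(O[Si](CC)(CC)CC)C=C | intermediate
9 | tiglic acid, (2E)-2-methylbut-2-enoic acid | C/C=C(\C)C(=O)O | starting material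
10 | methyl (2Z,4R,6R)-2-(chloromethyl)-6-methyl-4-{[(2E)-2-methylbut-2-enoyl]oxy}-6-(triethylsilyloxy)octa-2,7-dienoate | COC(=O)/C(CCl)=C/[C@H](OC(=O)/C(C)=C/C)C[C@@](C)(O[Si](CC)(CC)CC)C=C | intermediate
11 | methyl (2E,4R,6R)-6-methyl-4-{[(2E)-2-methylbut-2-enoyl]oxy}-2-[(4,4,5,5-tetramethyl-1,3,2-dioxaborolan-2-yl)methyl]-6-(triethylsilyloxy)octa-2,7-dienoate | COC(=O)/C(CB1OC(C)(C)C(C)(C)O1)=C/[C@H](OC(=O)/C(C)=C/C)C[C@@](C)(O[Si](CC)(CC)CC)C=C | intermediate
12 | acrolein, prop-2-enal | C=CC=O | starting material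
13 | methyl propiolate, methyl prop-2-ynoate | C#CC(=O)OC | starting material
14 | alkynylzinc, methyl 3-(methylzincio)prop-2-ynoate | C[Zn]C#CC(=O)OC | intermediate
15 | methyl (4R)-4-hydroxyhex-5-en-2-ynoate | COC(=O)C#C[C@H](O)C=C | intermediate
16 | methyl (4R)-4-(triethylsilyloxy)hex-5-en-2-ynoate | COC(=O)C#C[C@H](O[Si](CC)(CC)CC)C=C | intermediate
17 | alkenylcuprate, lithium methylcuprate adduct of 16 from syn-carbocupration (Cu on C2, cis to the new 3-methyl group) | [Li+].COC(=O)/C([Cu-]C)=C(/C)[C@H](O[Si](CC)(CC)CC)C=C | intermediate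
18 | methyl (2Z,4R)-3-methyl-4-(triethylsilyloxy)hexa-2,5-dienoate | COC(=O)/C=C(/C)[C@H](O[Si](CC)(CC)CC)C=C | intermediate
19 | (2Z,4R)-3-methyl-4-(triethylsilyloxy)hexa-2,5-dien-1-ol | OC/C=C(/C)[C@H](O[Si](CC)(CC)CC)C=C | intermediate
20 | (2Z,4R)-3-methyl-4-(triethylsilyloxy)hexa-2,5-dienal | O=C/C=C(/C)[C@H](O[Si](CC)(CC)CC)C=C | intermediate
21 | hydroxy ester, methyl (3S,4R,6R)-3-[(1S,2Z,4R)-1-hydroxy-3-methyl-4-(triethylsilyloxy)hexa-2,5-dien-1-yl]-6-methyl-4-{[(2E)-2-methylbut-2-enoyl]oxy}-2-methylidene-6-(triethylsilyloxy)oct-7-enoate | C=C(C(=O)OC)[C@@H]([C@@H](O)/C=C(/C)[C@H](O[Si](CC)(CC)CC)C=C)[C@H](OC(=O)/C(C)=C/C)C[C@@](C)(O[Si](CC)(CC)CC)C=C | intermediate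
22 | (1R,3R)-3-methyl-1-{(2S,3R)-4-methylidene-2-[(1Z,3R)-2-methyl-3-(triethylsilyloxy)penta-1,4-dien-1-yl]-5-oxooxolan-3-yl}-3-(triethylsilyloxy)pent-4-en-1-yl (2E)-2-methylbut-2-enoate | C=C1C(=O)O[C@@H](/C=C(/C)[C@H](O[Si](CC)(CC)CC)C=C)[C@H]1[C@H](OC(=O)/C(C)=C/C)C[C@@](C)(O[Si](CC)(CC)CC)C=C | intermediate
23 | (1R,3R)-3-hydroxy-1-{(2S,3R)-2-[(1Z,3R)-3-hydroxy-2-methylpenta-1,4-dien-1-yl]-4-methylidene-5-oxooxolan-3-yl}-3-methylpent-4-en-1-yl (2E)-2-methylbut-2-enoate | C=C1C(=O)O[C@@H](/C=C(/C)[C@H](O)C=C)[C@H]1[C@H](OC(=O)/C(C)=C/C)C[C@@](C)(O)C=C | intermediate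
24 | (3aR,4R,6R,7Z,9R,10Z,11aS)-6,9-dihydroxy-6,10-dimethyl-3-methylidene-2-oxo-2,3,3a,4,5,6,9,11a-octahydrocyclodeca[b]furan-4-yl (2E)-2-methylbut-2-enoate | C=C1C(=O)O[C@H]2/C=C(/C)[C@H](O)/C=C\[C@](C)(O)C[C@@H](OC(=O)/C(C)=C/C)[C@@H]12 | target

## Step count and risks

Total: 14 steps. Longest linear sequence: 9 steps (steps 1–6 and 12–14); the enal branch is 5 steps (7–11).

**Step 5 (the proposed new step).** Tiglate could attack C13 (the acrylate terminus) instead of C8, the chloride-rich medium could erode ligand control of the C8 configuration, and diene 8 can dimerise. The fallback uses known chemistry, sets out from diene 8 and comes back at chloride 10. Shi epoxidation of 8 (ketone derived from D-fructose, KHSO5 as Oxone, K2CO3, buffered MeCN–dimethoxymethane, 0 °C) at the more electron-rich trans C7=C8 olefin gives the vinyl epoxide methyl 2-{(2R,3R)-3-[(2R)-2-methyl-2-(triethylsilyloxy)but-3-en-1-yl]oxiran-2-yl}prop-2-enoate F1. LiCl with AcOH in THF opens it in the SN2' sense (chloride to C13, C8–O kept) to the hydroxy chloride methyl (2Z,4R,6R)-2-(chloromethyl)-4-hydroxy-6-methyl-6-(triethylsilyloxy)octa-2,7-dienoate F2. Yamaguchi esterification of F2 with tiglic acid 9 (2,4,6-trichlorobenzoyl chloride, Et3N, DMAP) gives 10.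

**Step 12.** The facial bias from C8 may be weak or opposite, the Z-enal 20 may isomerise, and the Lewis acid may ionise the allylic tiglate or the bis-allylic silyl ether. The fallback replaces substrate control by reagent control, sets out from chloride 10 and comes back at hydroxy ester 21. Palladium-catalysed borylation of 10 with the bis(diisopropyl tartrate glycolato)diboron enantiomer that leads to 21 (Pd2(dba)3, toluene) gives the tartrate allylboronate methyl (2E,4R,6R)-2-{[trans-4,5-bis(propan-2-yloxycarbonyl)-1,3,2-dioxaborolan-2-yl]methyl}-6-methyl-4-{[(2E)-2-methylbut-2-enoyl]oxy}-6-(triethylsilyloxy)octa-2,7-dienoate F3. This more Lewis-acidic Roush-type reagent adds to 20 at −78 °C in toluene over 4 Å sieves without any added Lewis acid; the chiral boron ester selects the aldehyde face, and through the chair transition state also the allyl face. Aqueous work-up gives 21, which lactonises to 22 as in step 12.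

**Step 14.** The ten-membered ring may form slowly or with the E olefin, and a ruthenium carbene may engage the methylidene lactone to give a six-membered ring. The fallback masks that olefin, sets out from diol 23 and comes back at target 24. Conjugate addition of dimethylamine (THF, 0 °C) to the methylidene lactone of 23 gives the amine (C11 epimers) 11,13-dihydro-13-(dimethylamino) derivative of 23 F4. Ring closure of its p-toluenesulfonate salt with the second-generation Hoveyda–Grubbs catalyst RuCl2(H2IMes)(=CH-C6H4-2-O-i-Pr) at higher temperature gives the macrocyclic amine 11,13-dihydro-13-(dimethylamino) derivative of 24 F5. Methyl iodide converts F5 into the quaternary salt 11,13-dihydro-13-(trimethylammonio) derivative of 24 iodide F6, which loses trimethylamine on treatment with NaHCO3 to give 24.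

## Further compounds

F1 | step 5 | methyl 2-{(2R,3R)-3-[(2R)-2-methyl-2-(triethylsilyloxy)but-3-en-1-yl]oxiran-2-yl}prop-2-enoate | C=C(C(=O)OC)[C@H]1O[C@@H]1C[C@@](C)(O[Si](CC)(CC)CC)C=C
F2 | step 5 | methyl (2Z,4R,6R)-2-(chloromethyl)-4-hydroxy-6-methyl-6-(triethylsilyloxy)octa-2,7-dienoate | COC(=O)/C(CCl)=C/[C@H](O)C[C@@](C)(O[Si](CC)(CC)CC)C=C
F3 | step 12 | methyl (2E,4R,6R)-2-{[trans-4,5-bis(propan-2-yloxycarbonyl)-1,3,2-dioxaborolan-2-yl]methyl}-6-methyl-4-{[(2E)-2-methylbut-2-enoyl]oxy}-6-(triethylsilyloxy)octa-2,7-dienoate (the SMILES omits the stereocentres of the enantiopure tartrate) | COC(=O)/C(CB1OC(C(=O)OC(C)C)C(C(=O)OC(C)C)O1)=C/[C@H](OC(=O)/C(C)=C/C)C[C@@](C)(O[Si](CC)(CC)CC)C=C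
F4 | step 14 | 11,13-dihydro-13-(dimethylamino) derivative of 23 (C11 epimers) | CN(C)CC1C(=O)O[C@@H](/C=C(/C)[C@H](O)C=C)[C@H]1[C@H](OC(=O)/C(C)=C/C)C[C@@](C)(O)C=C
F5 | step 14 | 11,13-dihydro-13-(dimethylamino) derivative of 24 (C11 epimers) | CN(C)CC1C(=O)O[C@H]2/C=C(/C)[C@H](O)/C=C\[C@](C)(O)C[C@@H](OC(=O)/C(C)=C/C)[C@@H]12
F6 | step 14 | 11,13-dihydro-13-(trimethylammonio) derivative of 24 iodide | [I-].C[N+](C)(C)CC1C(=O)O[C@H]2/C=C(/C)[C@H](O)/C=C\[C@](C)(O)C[C@@H](OC(=O)/C(C)=C/C)[C@@H]12
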